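The tetrahydrofuran ring (O1, C2 with the guaiacyl group, C3 with C9, C4 with the C7' aroyl group, C5) is cut at O1–C2 and C4–C5. C2 carries an aryl group that stabilises positive charge and C4 a carbonyl that stabilises negative charge, so C2–C3–C4 is a 1,3-zwitterion synthon, and O1–C5, bearing nothing, is formaldehyde. One Lewis-acid-catalysed (3+2) cycloaddition thus forms the ring, both bonds and the C2 stereocentre under control of C3. Its precursor is an enantiopure trans 2-aryl-3-(silyloxymethyl)cyclopropane-1,1-diester (aryl TIPS ether, primary TBDPS ether) from organocatalytic cyclopropanation of silylated coniferaldehyde; afterwards one ester is excised and the other becomes the syringyl ketone.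

Key step: step 5

Remarks on the chemistry
- All tetrahydrofurans are numbered O1, C2 (aryl), C3 (CH2O arm), C4 (acyl), C5. In this numbering the target is (2S,3R,4S), with each neighbouring pair of substituents trans.
- A purely invertive opening of the trans cyclopropane would give the 2,3-cis ring. The route therefore relies on ionic, reversible bonding at C2 in step 5.
- Assumption: in the fully silylated ketone the 3,4-trans C4 epimer is the more stable one, as is usual for vicinal substituents on a five-membered ring.
- Protecting groups: TIPS on both phenols and TBDPS on the primary alcohol replace TBS, because TBS ethers are the ones most likely to be lost to triflate Lewis acid (step 5) and to hot chloride (step 6).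

Step 1
Reactants: 1 coniferaldehyde
Product: 2 (E)-3-[3-methoxy-4-(triisopropylsilyloxy)phenyl]prop-2-enal
Conditions: TIPSCl, imidazole, DMF, rt
Reagents that add atoms: chlorotriisopropylsilane, CC(C)[Si](Cl)(C(C)C)C(C)C
Why: Routine silyl ether formation on a phenol, with TIPS chosen because aryl TIPS ethers resist base, nucleophiles and Lewis acid much better than aryl TBS ethers while keeping the ring electron-rich.

Step 2
Reactants: 2 (E)-3-[3-methoxy-4-(triisopropylsilyloxy)phenyl]prop-2-enal; 3 dimethyl bromomalonate
Product: 4 dimethyl (2R,3S)-2-formyl-3-[3-methoxy-4-(triisopropylsilyloxy)phenyl]cyclopropane-1,1-dicarboxylate (formyl and aryl trans)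
Conditions: (S)-2-[diphenyl(trimethylsilyloxy)methyl]pyrrolidine (20 mol%), 2,6-lutidine, CH2Cl2, 0 °C to rt
Reagents that add atoms: none
Why: Michael-initiated ring closure under iminium–enamine catalysis, in which the bromomalonate anion adds to the Si face of the β-carbon of the (E)-iminium ion (the face not shielded by the diphenyl(silyloxy)methyl group) and the enamine then displaces bromide (3-exo-tet) to give the trans cyclopropane, fixing the aryl carbon as S and the formyl carbon as R.

Step 3
Reactants: 4 dimethyl (2R,3S)-2-formyl-3-[3-methoxy-4-(triisopropylsilyloxy)phenyl]cyclopropane-1,1-dicarboxylate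
Product: 5 dimethyl (2R,3S)-2-(hydroxymethyl)-3-[3-methoxy-4-(triisopropylsilyloxy)phenyl]cyclopropane-1,1-dicarboxylate (crude, carried on at once)
Conditions: NaBH4, MeOH/CH2Cl2, −40 °C; AcOH quench at −40 °C
Reagents that add atoms: none
Why: Chemoselective borohydride reduction of an aldehyde beside esters, run cold and quenched with acid so that the new alkoxide has little chance to acylate onto the cis ester, with no stereocentre touched.

Step 4
Reactants: 5 dimethyl (2R,3S)-2-(hydroxymethyl)-3-[3-methoxy-4-(triisopropylsilyloxy)phenyl]cyclopropane-1,1-dicarboxylate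
Product: 6 dimethyl (2R,3S)-2-[(tert-butyldiphenylsilyloxy)methyl]-3-[3-methoxy-4-(triisopropylsilyloxy)phenyl]cyclopropane-1,1-dicarboxylate
Conditions: TBDPSCl, imidazole, DMF, 0 °C
Reagents that add atoms: tert-butyl(chloro)diphenylsilane, CC(C)(C)[Si](Cl)(c1ccccc1)c1ccccc1
Why: Silyl ether formation on a primary alcohol is fast enough to outrun lactonisation, and the TBDPS group is chosen for its resistance to acid and to chloride in steps 5 and 6.

Step 5
Reactants: 6 dimethyl (2R,3S)-2-[(tert-butyldiphenylsilyloxy)methyl]-3-[3-methoxy-4-(triisopropylsilyloxy)phenyl]cyclopropane-1,1-dicarboxylate; 7 formaldehyde (charged as dry paraformaldehyde)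
Product: 8 dimethyl (2S,3R)-3-[(tert-butyldiphenylsilyloxy)methyl]-2-[3-methoxy-4-(triisopropylsilyloxy)phenyl]tetrahydrofuran-4,4-dicarboxylate (2,3-trans)
Conditions: (CH2O)n (5 equiv), Sn(OTf)2 (10–20 mol%), 4 Å MS, ClCH2CH2Cl, rt to 40 °C
Reagents that add atoms: none
Why: Sn(OTf)2 chelates the geminal diester and heterolyses the cyclopropane bond between the aryl-bearing and the malonate carbon (future C2 and C4), giving a tin malonate enolate and a benzylic cation stabilised by the 4-silyloxy-3-methoxyphenyl ring; the formaldehyde oxygen bonds to C2 and the malonate carbon then bonds to the oxocarbenium carbon C5. The closest known reaction type is the Lewis-acid-catalysed (3+2) cycloaddition of 2-arylcyclopropane-1,1-diesters with aldehydes to 2-aryltetrahydrofuran diesters, including 2,3-disubstituted cyclopropanes, with formaldehyde as the smallest aldehyde partner. The one ring formed is closed by the C4–C5 bond, an aldol-type attack of the enolate carbon on the C5=O1 oxocarbenium unit lying inside the ring, formally 5-endo-trig (5-enolexo). The one new stereocentre, C2, is controlled by the C3 centre set in step 2, whose bonds are never broken and which therefore also carries the absolute configuration through the step, the aryl group settling trans to the C3 silyloxymethyl arm. The step needs 2,3-trans selectivity although a purely invertive opening of the trans cyclopropane would give the cis ring: the very electron-rich aryl group makes bond breaking at C2 ionic and lets the C2–O1 bond of any cis adduct re-ionise under the Lewis acid, so the mixture should drain to the less crowded trans isomer. Two ester acceptors are kept because a ketone acceptor could close through its own oxygen onto the cation, and TIPS and TBDPS ethers are used because they tolerate triflate Lewis acids better than TBS ethers.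

Step 6
Reactants: 8 dimethyl (2S,3R)-3-[(tert-butyldiphenylsilyloxy)methyl]-2-[3-methoxy-4-(triisopropylsilyloxy)phenyl]tetrahydrofuran-4,4-dicarboxylate
Product: 9 methyl (2S,3R)-3-[(tert-butyldiphenylsilyloxy)methyl]-2-[3-methoxy-4-(triisopropylsilyloxy)phenyl]tetrahydrofuran-4-carboxylate, as a mixture of C4 epimers
Conditions: LiCl, H2O (2 equiv), DMSO, 140 °C
Reagents that add atoms: none
Why: Krapcho dealkoxycarbonylation (chloride attack at the ester methyl group, loss of CO2, protonation of the ester enolate) leaves C2 and C3 untouched, while C4 forms without reliable control and is corrected in step 9.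

Step 7
Reactants: 9 methyl (2S,3R)-3-[(tert-butyldiphenylsilyloxy)methyl]-2-[3-methoxy-4-(triisopropylsilyloxy)phenyl]tetrahydrofuran-4-carboxylate (C4 epimers)
Product: 10 (2S,3R)-3-[(tert-butyldiphenylsilyloxy)methyl]-N-methoxy-2-[3-methoxy-4-(triisopropylsilyloxy)phenyl]-N-methyltetrahydrofuran-4-carboxamide, as a mixture of C4 epimers
Conditions: MeNH(OMe)·HCl, iPrMgCl, THF, −20 to 0 °C
Reagents that add atoms: N,O-dimethylhydroxylamine hydrochloride, CNOC.Cl
Why: Direct aminolysis of the ester by the chloromagnesium amide of N,O-dimethylhydroxylamine (Weinreb amide synthesis) proceeds at low temperature on secondary esters and leaves silyl ethers and the benzylic ether alone.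

Step 8
Reactants: 11 4-bromo-2,6-dimethoxyphenol
Product: 12 (4-bromo-2,6-dimethoxyphenoxy)triisopropylsilane
Conditions: TIPSCl, imidazole, DMF, 40 °C
Reagents that add atoms: chlorotriisopropylsilane, CC(C)[Si](Cl)(C(C)C)C(C)C
Why: Phenol silylation removes the acidic proton before lithiation and installs a group that comes off together with the other silyl ethers in the last step.

Step 9
Reactants: 10 (2S,3R)-3-[(tert-butyldiphenylsilyloxy)methyl]-N-methoxy-2-[3-methoxy-4-(triisopropylsilyloxy)phenyl]-N-methyltetrahydrofuran-4-carboxamide (C4 epimers); 12 (4-bromo-2,6-dimethoxyphenoxy)triisopropylsilane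
Product: 15 [(2S,3R,4S)-3-[(tert-butyldiphenylsilyloxy)methyl]-2-[3-methoxy-4-(triisopropylsilyloxy)phenyl]tetrahydrofuran-4-yl][3,5-dimethoxy-4-(triisopropylsilyloxy)phenyl]methanone, via aryllithium 13 (not isolated), via C4-epimeric ketone 14 (not isolated)
Conditions: 12 (1.5 equiv), n-BuLi, THF, −78 °C; then 10, −78 to −40 °C; AcOH quench; then DBU, THF, rt
Reagents that add atoms: none
Why: Bromine–lithium exchange and addition of the aryllithium to the Weinreb amide give a chelated tetrahedral adduct that releases the ketone only on quench (no over-addition), after which DBU equilibrates the now acidic C4–H through the enolate to the 3,4-trans epimer, ring opening by β-elimination being the reverse of a 5-endo-trig closure and therefore stereoelectronically slow.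

Step 10
Reactants: 15 [(2S,3R,4S)-3-[(tert-butyldiphenylsilyloxy)methyl]-2-[3-methoxy-4-(triisopropylsilyloxy)phenyl]tetrahydrofuran-4-yl][3,5-dimethoxy-4-(triisopropylsilyloxy)phenyl]methanone
Product: 16 (4-hydroxy-3,5-dimethoxyphenyl)[(2S,3R,4S)-2-(4-hydroxy-3-methoxyphenyl)-3-(hydroxymethyl)tetrahydrofuran-4-yl]methanone (CNP0169680.1)
Conditions: TBAF, AcOH (1:1, excess), THF, 0 °C to rt
Reagents that add atoms: none
Why: Fluoride-mediated desilylation removes both aryl TIPS ethers and the primary TBDPS ether in one operation, and the acetic acid buffer keeps the medium too weakly basic to enolise C4 (which, once C9–OH is free, could leak to a cis hemiketal) or to push the phenols toward quinone methide chemistry.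

Compound list
1 | coniferaldehyde, (E)-3-(4-hydroxy-3-methoxyphenyl)prop-2-enal | COc1cc(/C=C/C=O)ccc1O | starting material
2 | (E)-3-[3-methoxy-4-(triisopropylsilyloxy)phenyl]prop-2-enal | COc1cc(/C=C/C=O)ccc1O[Si](C(C)C)(C(C)C)C(C)C | intermediate
3 | dimethyl bromomalonate | COC(=O)C(Br)C(=O)OC | starting material
4 | dimethyl (2R,3S)-2-formyl-3-[3-methoxy-4-(triisopropylsilyloxy)phenyl]cyclopropane-1,1-dicarboxylate | COc1cc([C@@H]2[C@@H](C=O)C2(C(=O)OC)C(=O)OC)ccc1O[Si](C(C)C)(C(C)C)C(C)C | intermediate
5 | dimethyl (2R,3S)-2-(hydroxymethyl)-3-[3-methoxy-4-(triisopropylsilyloxy)phenyl]cyclopropane-1,1-dicarboxylate | COc1cc([C@@H]2[C@@H](CO)C2(C(=O)OC)C(=O)OC)ccc1O[Si](C(C)C)(C(C)C)C(C)C | intermediate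
6 | dimethyl (2R,3S)-2-[(tert-butyldiphenylsilyloxy)methyl]-3-[3-methoxy-4-(triisopropylsilyloxy)phenyl]cyclopropane-1,1-dicarboxylate (trans; key-step precursor) | COc1cc([C@@H]2[C@@H](CO[Si](c3ccccc3)(c3ccccc3)C(C)(C)C)C2(C(=O)OC)C(=O)OC)ccc1O[Si](C(C)C)(C(C)C)C(C)C | intermediate
7 | formaldehyde (used as paraformaldehyde) | C=O | starting material
8 | dimethyl (2S,3R)-3-[(tert-butyldiphenylsilyloxy)methyl]-2-[3-methoxy-4-(triisopropylsilyloxy)phenyl]tetrahydrofuran-4,4-dicarboxylate (2,3-trans; key-step product) | COc1cc([C@H]2OCC(C(=O)OC)(C(=O)OC)[C@@H]2CO[Si](c3ccccc3)(c3ccccc3)C(C)(C)C)ccc1O[Si](C(C)C)(C(C)C)C(C)C | intermediate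
9 | methyl (2S,3R)-3-[(tert-butyldiphenylsilyloxy)methyl]-2-[3-methoxy-4-(triisopropylsilyloxy)phenyl]tetrahydrofuran-4-carboxylate, C4 epimer mixture | COc1cc([C@H]2OCC(C(=O)OC)[C@@H]2CO[Si](c3ccccc3)(c3ccccc3)C(C)(C)C)ccc1O[Si](C(C)C)(C(C)C)C(C)C | intermediate
10 | (2S,3R)-3-[(tert-butyldiphenylsilyloxy)methyl]-N-methoxy-2-[3-methoxy-4-(triisopropylsilyloxy)phenyl]-N-methyltetrahydrofuran-4-carboxamide, C4 epimer mixture | COc1cc([C@H]2OCC(C(=O)N(C)OC)[C@@H]2CO[Si](c3ccccc3)(c3ccccc3)C(C)(C)C)ccc1O[Si](C(C)C)(C(C)C)C(C)C | intermediate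
11 | 4-bromo-2,6-dimethoxyphenol | COc1cc(Br)cc(OC)c1O | starting material
12 | (4-bromo-2,6-dimethoxyphenoxy)triisopropylsilane | COc1cc(Br)cc(OC)c1O[Si](C(C)C)(C(C)C)C(C)C | intermediate
13 | [3,5-dimethoxy-4-(triisopropylsilyloxy)phenyl]lithium | [Li]c1cc(OC)c(O[Si](C(C)C)(C(C)C)C(C)C)c(OC)c1 | intermediate
14 | [(2S,3R)-3-[(tert-butyldiphenylsilyloxy)methyl]-2-[3-methoxy-4-(triisopropylsilyloxy)phenyl]tetrahydrofuran-4-yl][3,5-dimethoxy-4-(triisopropylsilyloxy)phenyl]methanone, C4 epimer mixture | COc1cc([C@H]2OCC(C(=O)c3cc(OC)c(O[Si](C(C)C)(C(C)C)C(C)C)c(OC)c3)[C@@H]2CO[Si](c3ccccc3)(c3ccccc3)C(C)(C)C)ccc1O[Si](C(C)C)(C(C)C)C(C)C | intermediate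
15 | [(2S,3R,4S)-3-[(tert-butyldiphenylsilyloxy)methyl]-2-[3-methoxy-4-(triisopropylsilyloxy)phenyl]tetrahydrofuran-4-yl][3,5-dimethoxy-4-(triisopropylsilyloxy)phenyl]methanone (all-trans) | COc1cc([C@H]2OC[C@@H](C(=O)c3cc(OC)c(O[Si](C(C)C)(C(C)C)C(C)C)c(OC)c3)[C@@H]2CO[Si](c3ccccc3)(c3ccccc3)C(C)(C)C)ccc1O[Si](C(C)C)(C(C)C)C(C)C | intermediate
16 | (4-hydroxy-3,5-dimethoxyphenyl)[(2S,3R,4S)-2-(4-hydroxy-3-methoxyphenyl)-3-(hydroxymethyl)tetrahydrofuran-4-yl]methanone | COc1cc([C@H]2OC[C@@H](C(=O)c3cc(OC)c(O)c(OC)c3)[C@@H]2CO)ccc1O | target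

Total step count: 10. Longest linear sequence: 9 steps (steps 1–7, 9 and 10 from coniferaldehyde); step 8 is a one-step side branch.

Steps most likely to fail

1. Step 5. Paraformaldehyde may release monomer too slowly, so that the Lewis-acid-opened cyclopropane loses a proton or oligomerises instead of being trapped, and equilibration at C2 may stop short of the trans ring. Fallback, from 6 and back to the route at 8: the same two bonds are made one at a time by ordinary reactions. Sc(OTf)3-catalysed methanolysis of 6 opens the ring at the benzylic carbon to the γ-methoxy malonate F1. Base-catalysed hydroxymethylation of its malonate C–H (paraformaldehyde, cat. DBU, THF) gives the hydroxymethyl malonate F2. BF3·OEt2 in CH2Cl2 then ionises the benzylic methyl ether, and the primary hydroxyl closes onto C2 with loss of methanol to give 8, again trans under thermodynamic control.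

2. Step 6. Chloride and the basic salts that build up in hot wet DMSO may strip the aryl silyl ether, and the long heating may degrade the benzylic ether. Fallback, from 8 and back to the route at 9: NaOH (1 equiv) in THF/H2O at 0 °C saponifies one ester to the half-acid F3. Its triethylammonium salt is then decarboxylated in DMSO at about 110 °C, which reaches 9 without chloride or hydroxide at high temperature.

3. Step 3. The freed hydroxymethyl group may acylate onto the cis ester (lactonisation) before it can be silylated. Fallback, from 4 and back to the route at 6: lactonisation is allowed to run to completion (NaBH4, then cat. TsOH, via 5) to give the bicyclic lactone F4. LiOH (1 equiv, THF/H2O, 0 °C) opens it to the lithium hydroxy carboxylate F5, in which the remaining methyl ester sits trans to the hydroxymethyl group and cannot lactonise. Silylation in DMF (TBDPSCl, imidazole; the silyl ester falls off on work-up) gives the silyl ether acid F6, which is esterified at once with TMSCHN2 (MeOH/toluene, 0 °C) to 6.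

Further compounds
F1 | step 5 | dimethyl 2-[(2R)-1-(tert-butyldiphenylsilyloxy)-3-methoxy-3-[3-methoxy-4-(triisopropylsilyloxy)phenyl]propan-2-yl]malonate, mixture at the benzylic carbon | COc1cc(C(OC)[C@@H](CO[Si](c2ccccc2)(c2ccccc2)C(C)(C)C)C(C(=O)OC)C(=O)OC)ccc1O[Si](C(C)C)(C(C)C)C(C)C
F2 | step 5 | dimethyl 2-[(2R)-1-(tert-butyldiphenylsilyloxy)-3-methoxy-3-[3-methoxy-4-(triisopropylsilyloxy)phenyl]propan-2-yl]-2-(hydroxymethyl)malonate, mixture at the benzylic carbon | COc1cc(C(OC)[C@@H](CO[Si](c2ccccc2)(c2ccccc2)C(C)(C)C)C(CO)(C(=O)OC)C(=O)OC)ccc1O[Si](C(C)C)(C(C)C)C(C)C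
F3 | step 6 | (2S,3R)-3-[(tert-butyldiphenylsilyloxy)methyl]-4-(methoxycarbonyl)-2-[3-methoxy-4-(triisopropylsilyloxy)phenyl]tetrahydrofuran-4-carboxylic acid, C4 not defined | COc1cc([C@H]2OCC(C(=O)O)(C(=O)OC)[C@@H]2CO[Si](c3ccccc3)(c3ccccc3)C(C)(C)C)ccc1O[Si](C(C)C)(C(C)C)C(C)C
F4 | step 3 | methyl (1S,5R,6S)-6-[3-methoxy-4-(triisopropylsilyloxy)phenyl]-2-oxo-3-oxabicyclo[3.1.0]hexane-1-carboxylate | COc1cc([C@@H]2[C@H]3COC(=O)[C@]32C(=O)OC)ccc1O[Si](C(C)C)(C(C)C)C(C)C
F5 | step 3 | lithium (1R,2R,3S)-2-(hydroxymethyl)-1-(methoxycarbonyl)-3-[3-methoxy-4-(triisopropylsilyloxy)phenyl]cyclopropane-1-carboxylate (carboxylate cis to the hydroxymethyl group) | COc1cc([C@@H]2[C@@H](CO)[C@]2(C(=O)[O-])C(=O)OC)ccc1O[Si](C(C)C)(C(C)C)C(C)C.[Li+]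
F6 | step 3 | (1R,2R,3S)-2-[(tert-butyldiphenylsilyloxy)methyl]-1-(methoxycarbonyl)-3-[3-methoxy-4-(triisopropylsilyloxy)phenyl]cyclopropane-1-carboxylic acid | COc1cc([C@@H]2[C@@H](CO[Si](c3ccccc3)(c3ccccc3)C(C)(C)C)[C@]2(C(=O)O)C(=O)OC)ccc1O[Si](C(C)C)(C(C)C)C(C)C
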